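(The numbers in the tables come from a simulation for an exercise; scatter was added.)

The blue run, with the lightest charge of starting material, holds 8.9 % of it as target at 3.00 h, and we want to know what that says about a flask charged with 0.20 M at 5.0 h.

| setting | blue | green | teal | flask |
|---|---|---|---|---|
| starting material | 0.10 M | 0.40 M | 0.20 M | 0.20 M |
| reagent in the second phase | 0.22 M | 0.22 M | 0.44 M | 0.220 M |
| remark | run made earlier | run made earlier | run made earlier |  |
| time |  |  |  | 5.0 h |
| volume of the second phase over the first |  |  |  | 1.0 |

- blue (time / h: target / %): 0.417: 0.2; 1.00: 2.2; 2.00: 5.4; 3.00: 8.9
- green (time / h: target / %): 0.833: 1.2; 1.50: 4.5; 2.50: 5.1; 3.00: 7.0
- teal (time / h: target / %): 0.833: 2.9; 1.50: 7.8; 2.50: 12.0; 3.00: 13.5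

(readings scatter by 0.5 percentage points)

- in the second phase: reagent in the second phase; everything else is in the first
- charges count per volume of the first phase; a concentration in a rate is the amount of a species over the volume of its own phase; every rate counts per litre of the first phase
- the earlier runs were read with a standard deviation of 0.5 percentage points
- the earlier runs hold the two phases in the same ratio of volumes as the flask asked about

- how much target there is at 5.0 h, in percent of the starting material charged
- the change that raises the amount of target at 5.0 h, in percent of the starting material charged most ("none" if none brings more than 2 percentage points) (south-west / west / none)
- amount of target at 5.0 h, in percent of the starting material charged, after west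

- south-west: doubling the amount of reagent in the second phase, all else as stated
- west: doubling the transfer coefficient of the reagent in the second phase, all else as stated

We start from two extreme versions of the flask. If transfer from the second phase controlled the flask, it would make the same amount per hour as blue and reach 7.42 %. If the reaction controlled it, it would convert blue's fraction of its charge per hour and reach 14.8 %.

The green run places the flask between these, since at the same reagent charge a charge of starting material 4.00 times blue's had made 3.15 times the target by the same hour, a reading that carries their scatter. We put the two steps in series, so that reciprocal rates add. The last readings of blue and green then give, as readings, a pseudo-first-order constant of 0.0326 h⁻¹ and a supply ceiling, the rate of target that transfer allows at this reagent charge, of 0.0328 M h⁻¹.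

For the flask we reckon 13.6 %, nearer the upper extreme than the lower. West doubles the transfer coefficient, which we take to double the ceiling, and that gives 14.8 %. South-west puts the flask on the charges of the teal run, whose last reading extended in a straight line gives 22.5 %, more than west, so we choose south-west.

The forecast says 12.5 %, south-west and 14 %, lower than ours on the first count: “Allowing for the lag and slight depletion gives about 12.5% at 5 h.”

The flask gives 12.3 %, with south-west best at 6.4 percentage points, and 13.3 % after west.

    starting material + reagent in the reaction phase → target (k = 0.133 M⁻¹ min⁻¹)
    reagent in the reaction phase + target → over-reacted product (k = 0.126 M⁻¹ min⁻¹)
    reagent in the reaction phase ⇌ reagent in the second phase, rate k3*([reagent in the reaction phase] - [reagent in the second phase]/K3) per volume of the first phase (partition coefficient = 14.0, kL = 0.0422 min⁻¹)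
    starting material ⇌ dormant form (K = 1.54, k = 0.503 min⁻¹)

At 5.00 h the flask's starting material enters the dormant form 380 times faster than it enters target, counting that forward rate alone, and 33.5 % stands free beside 51.6 % dormant. Over 5.0 h target formed in the flask on average at 15.0 % of the ceiling we read, and west added 1.1 points. The neighbour charged with 0.80 M, reckoned under the same ceiling, comes to 9.08 % and gives 7.91 %.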